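**Retrosynthetic overview**
- The target is a (4R)-4-aryl-3,4-dihydrocoumarin. The last operations are hydrogenolysis of three benzyl ethers and oxidation of a C2 lactol to the lactone.
- Key disconnection: C2–C3 and C4–C4a are made together in a catalytic asymmetric formal [4+2] between an aryl dimethyl orthoformate of ring A (C2 at the orthoester level) and 3,4-bis(benzyloxy)styrene. Ring C (the pyran ring) is the only ring formed; the three benzene rings are bought.
- Enabling feature: O1–C8a=C4a of ring A is an aryl enol ether whose C4a is para to the C7 oxygen. Once C2 is a dioxycarbenium ion, C2=O1(+)–C8a=C4a is a cationic 2-oxadiene, and the oxygen para to the vinyl group on the catechol ring stabilises positive charge at C4.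
- Ring A fragment: from 2,4-dihydroxybenzaldehyde by O-differentiation (MOM on the para oxygen, benzyl on the ortho oxygen), Wittig reaction with the dimethoxybenzyl ylide, alkene-selective hydrogenation and MOM removal.
- Styrene fragment: methylenation of 3,4-bis(benzyloxy)benzaldehyde.

Key step: step 8

Remark: the sense of induction of the chiral acid cannot be predicted with certainty, so the catalyst antipode that delivers the (4R) series is to be fixed in a first screen; both antipodes are accessible from (R)- or (S)-BINOL.

**Step 1**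
Reactants: 1 2,4-dihydroxybenzaldehyde
Product: 2 2-hydroxy-4-(methoxymethoxy)benzaldehyde
Conditions: MOMCl (1.1 equiv), K2CO3, acetone, 0 °C to rt
Reagents that add atoms: chloromethyl methyl ether, COCCl
Why: Williamson-type O-alkylation should go to the free, more acidic 4-OH, because the 2-OH is held in a hydrogen bond to the formyl oxygen.

**Step 2**
Reactants: 2 2-hydroxy-4-(methoxymethoxy)benzaldehyde
Product: 3 2-(benzyloxy)-4-(methoxymethoxy)benzaldehyde
Conditions: BnBr, K2CO3, DMF, 60 °C
Reagents that add atoms: benzyl bromide, BrCc1ccccc1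
Why: Williamson ether synthesis on the remaining phenol under more forcing conditions; the MOM acetal and the aldehyde are stable to carbonate base.

**Step 3**
Reactants: 3 2-(benzyloxy)-4-(methoxymethoxy)benzaldehyde; 4 (3,4-dimethoxybenzyl)triphenylphosphonium bromide
Product: 6 2-(benzyloxy)-1-[2-(3,4-dimethoxyphenyl)ethenyl]-4-(methoxymethoxy)benzene as an E/Z mixture, via benzylic phosphorus ylide 5 (not isolated)
Conditions: 4, KOtBu, THF, 0 °C; then 3, 0 °C to rt
Reagents that add atoms: none
Why: Wittig olefination with a semi-stabilised ylide should give the stilbene as an E/Z mixture, which does not matter because the double bond is saturated in step 4.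

**Step 4**
Reactants: 6 2-(benzyloxy)-1-[2-(3,4-dimethoxyphenyl)ethenyl]-4-(methoxymethoxy)benzene
Product: 7 2-(benzyloxy)-1-[2-(3,4-dimethoxyphenyl)ethyl]-4-(methoxymethoxy)benzene
Conditions: H2 (1 atm), Pd/C, Ph2S (cat.), EtOAc, rt
Reagents that add atoms: none
Why: Chemoselective heterogeneous hydrogenation over sulfur-poisoned Pd/C, a known way to saturate alkenes while aryl benzyl ethers remain; the MOM acetal is inert.

**Step 5**
Reactants: 7 2-(benzyloxy)-1-[2-(3,4-dimethoxyphenyl)ethyl]-4-(methoxymethoxy)benzene
Product: 8 3-(benzyloxy)-4-[2-(3,4-dimethoxyphenyl)ethyl]phenol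
Conditions: 3 M HCl (aq), MeOH/THF, 50 °C
Reagents that add atoms: none
Why: Acid-catalysed acetal hydrolysis (MOM cleavage) frees the phenol para to the side chain, while benzyl and methyl aryl ethers are stable to dilute HCl.

**Step 6**
Reactants: 9 3,4-bis(benzyloxy)benzaldehyde
Product: 10 1,2-bis(benzyloxy)-4-ethenylbenzene
Conditions: Ph3PCH3Br, KOtBu, THF, 0 °C to rt
Reagents that add atoms: methyltriphenylphosphonium bromide, C[P+](c1ccccc1)(c1ccccc1)c1ccccc1.[Br-]
Why: Wittig methylenation of an aromatic aldehyde with the non-stabilised ylide; benzyl ethers are inert.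

**Step 7**
Reactants: 8 3-(benzyloxy)-4-[2-(3,4-dimethoxyphenyl)ethyl]phenol
Product: 11 2-(benzyloxy)-4-(dimethoxymethoxy)-1-[2-(3,4-dimethoxyphenyl)ethyl]benzene (aryl dimethyl orthoformate)
Conditions: HC(OMe)3 (large excess, as solvent), pyridinium p-toluenesulfonate (cat.), 90 °C, MeOH distilled off; excess HC(OMe)3 removed in vacuo, crude product used directly
Reagents that add atoms: trimethyl orthoformate, COC(OC)OC
Why: Acid-catalysed orthoester exchange of an orthoformate with a phenol, driven by removal of methanol and the excess of orthoformate; only one phenolic OH is present, so a single mixed orthoformate can form.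

**Step 8**
Reactants: 11 2-(benzyloxy)-4-(dimethoxymethoxy)-1-[2-(3,4-dimethoxyphenyl)ethyl]benzene; 10 1,2-bis(benzyloxy)-4-ethenylbenzene
Product: 14 (4R)-7-(benzyloxy)-4-[3,4-bis(benzyloxy)phenyl]-6-[2-(3,4-dimethoxyphenyl)ethyl]-3,4-dihydro-2H-chromen-2-ol as a mixture of C2 epimers, via aryloxy(methoxy)carbenium ion 12 (not isolated), via 2-methoxychroman acetal 13 (not isolated)
Conditions: 10 (1.5 equiv, added slowly), chiral BINOL-derived imidodiphosphorimidate Brønsted acid (IDPi, 3 mol %), 5 Å MS, CH2Cl2, −40 °C; then THF, 1 M HCl (aq), rt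
Reagents that add atoms: water, O
Why: Proposed new method: the acid ionises the orthoester with loss of methanol (taken up by the sieves; loss of phenol 8 instead is reversible and unproductive) to the carbenium ion 12, whose C2=O1(+)–C8a=C4a unit is a cationic 2-oxadiene; the terminal CH2 of 10 adds to C2 (C2–C3 bond), positive charge builds at the benzylic C4, and C4a of ring A closes onto C4 (C4–C4a bond) with loss of a proton that returns the catalyst. The closest known reaction types are the oxa-Povarov reaction, in which Lewis acids promote this formal inverse-demand [4+2] of aryl oxocarbenium ions with styrenes to give 2,4-disubstituted chromans, and the imidodiphosphorimidate-catalysed asymmetric formal cycloadditions of styrenes with small cationic heterodienes; the formate-level dioxycarbenium ion and the asymmetric version are new. Ring C is closed as a formal [4+2] cycloaddition that is probably stepwise or highly asynchronous, the second bond forming in a six-membered Friedel–Crafts closure in which the C8a=C4a bond of the arene lies inside the new ring. The stereocentre C4 is set in the C4–C4a bond formation by the confined chiral counter-anion, which should shield one face of the benzylic cation (catalyst control), whereas the acetal centre C2 forms without control and is erased in step 9. The step needs Markovnikov addition (secured by the benzyloxy group para to the vinyl group), closure at C4a and not at C8 (C4a is para to the C7 benzyloxy group and unhindered, C8 lies between two oxygens), and ionisation of the orthoester ahead of protonation of the styrene (orthoesters ionise far more readily than styrenes are protonated, and the low temperature should slow cationic oligomerisation of 10). The aqueous HCl then hydrolyses the mixed acetal 13 to the lactol 14.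

**Step 9**
Reactants: 14 (4R)-7-(benzyloxy)-4-[3,4-bis(benzyloxy)phenyl]-6-[2-(3,4-dimethoxyphenyl)ethyl]-3,4-dihydro-2H-chromen-2-ol
Product: 15 (4R)-7-(benzyloxy)-4-[3,4-bis(benzyloxy)phenyl]-6-[2-(3,4-dimethoxyphenyl)ethyl]-3,4-dihydro-2H-chromen-2-one
Conditions: [C5H5NH][CrO3Cl] (pyridinium chlorochromate), Celite, CH2Cl2, rt
Reagents that add atoms: none
Why: Lactol-to-lactone oxidation with hexavalent chromium, the reaction type used to turn 4-arylchroman-2-ols into 4-aryl-3,4-dihydrocoumarins; both C2 epimers converge and C4, which is not alpha to the new carbonyl, is not touched.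

**Step 10**
Reactants: 15 (4R)-7-(benzyloxy)-4-[3,4-bis(benzyloxy)phenyl]-6-[2-(3,4-dimethoxyphenyl)ethyl]-3,4-dihydro-2H-chromen-2-one
Product: 16 (4R)-4-(3,4-dihydroxyphenyl)-6-[2-(3,4-dimethoxyphenyl)ethyl]-7-hydroxy-3,4-dihydro-2H-chromen-2-one (CNP0376539.1)
Conditions: H2 (1 atm), Pd/C, EtOAc/THF, rt
Reagents that add atoms: none
Why: Hydrogenolysis of the three aryl benzyl ethers over Pd/C in a non-nucleophilic solvent should leave the aryl methyl ethers, the lactone and the C4 stereocentre (no benzylic C–O bond at C4) intact.

**Compound list**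
1 | 2,4-dihydroxybenzaldehyde | O=Cc1ccc(O)cc1O | starting material
2 | 2-hydroxy-4-(methoxymethoxy)benzaldehyde | O=Cc1ccc(OCOC)cc1O | intermediate
3 | 2-(benzyloxy)-4-(methoxymethoxy)benzaldehyde | O=Cc1ccc(OCOC)cc1OCc1ccccc1 | intermediate
4 | (3,4-dimethoxybenzyl)triphenylphosphonium bromide | COc1ccc(C[P+](c2ccccc2)(c2ccccc2)c2ccccc2)cc1OC.[Br-] | starting material
5 | (3,4-dimethoxybenzylidene)triphenylphosphorane (ylide, not isolated) | COc1ccc(C=P(c2ccccc2)(c2ccccc2)c2ccccc2)cc1OC | intermediate
6 | 2-(benzyloxy)-1-[2-(3,4-dimethoxyphenyl)ethenyl]-4-(methoxymethoxy)benzene (E/Z mixture) | COCOc1ccc(C=Cc2ccc(OC)c(OC)c2)c(OCc2ccccc2)c1 | intermediate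
7 | 2-(benzyloxy)-1-[2-(3,4-dimethoxyphenyl)ethyl]-4-(methoxymethoxy)benzene | COCOc1ccc(CCc2ccc(OC)c(OC)c2)c(OCc2ccccc2)c1 | intermediate
8 | 3-(benzyloxy)-4-[2-(3,4-dimethoxyphenyl)ethyl]phenol | COc1ccc(CCc2ccc(O)cc2OCc2ccccc2)cc1OC | intermediate
9 | 3,4-bis(benzyloxy)benzaldehyde | O=Cc1ccc(OCc2ccccc2)c(OCc2ccccc2)c1 | starting material
10 | 1,2-bis(benzyloxy)-4-ethenylbenzene | C=Cc1ccc(OCc2ccccc2)c(OCc2ccccc2)c1 | intermediate
11 | 2-(benzyloxy)-4-(dimethoxymethoxy)-1-[2-(3,4-dimethoxyphenyl)ethyl]benzene | COc1ccc(CCc2ccc(OC(OC)OC)cc2OCc2ccccc2)cc1OC | intermediate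
12 | {3-(benzyloxy)-4-[2-(3,4-dimethoxyphenyl)ethyl]phenoxy}(methoxy)methylium ion, ion pair with the catalyst anion (not isolated) | COc1ccc(CCc2ccc(O[CH+]OC)cc2OCc2ccccc2)cc1OC | intermediate
13 | (4R)-7-(benzyloxy)-4-[3,4-bis(benzyloxy)phenyl]-6-[2-(3,4-dimethoxyphenyl)ethyl]-2-methoxy-3,4-dihydro-2H-chromene, C2 epimer mixture (not isolated) | COc1ccc(CCc2cc3c(cc2OCc2ccccc2)OC(OC)C[C@@H]3c2ccc(OCc3ccccc3)c(OCc3ccccc3)c2)cc1OC | intermediate
14 | (4R)-7-(benzyloxy)-4-[3,4-bis(benzyloxy)phenyl]-6-[2-(3,4-dimethoxyphenyl)ethyl]-3,4-dihydro-2H-chromen-2-ol, C2 epimer mixture | COc1ccc(CCc2cc3c(cc2OCc2ccccc2)OC(O)C[C@@H]3c2ccc(OCc3ccccc3)c(OCc3ccccc3)c2)cc1OC | intermediate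
15 | (4R)-7-(benzyloxy)-4-[3,4-bis(benzyloxy)phenyl]-6-[2-(3,4-dimethoxyphenyl)ethyl]-3,4-dihydro-2H-chromen-2-one | COc1ccc(CCc2cc3c(cc2OCc2ccccc2)OC(=O)C[C@@H]3c2ccc(OCc3ccccc3)c(OCc3ccccc3)c2)cc1OC | intermediate
16 | (4R)-4-(3,4-dihydroxyphenyl)-6-[2-(3,4-dimethoxyphenyl)ethyl]-7-hydroxy-3,4-dihydro-2H-chromen-2-one | COc1ccc(CCc2cc3c(cc2O)OC(=O)C[C@@H]3c2ccc(O)c(O)c2)cc1OC | target

**Step count and risks**
Total step count: 10. Longest linear sequence: 9 steps (steps 1 to 5, then 7 to 10); step 6 is a one-step branch.

Steps most likely to fail: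

1. Step 8 (proposed new method). The orthoester may ionise by loss of the phenol instead of methanol, the styrene may oligomerise under acid before it is intercepted, or the facial selectivity of the ring closure may be poor. Fallback with known chemistry, setting out from aldehyde 9 and phenol 8 and returning at lactol 14: aldehyde 9 is homologated with (triphenylphosphoranylidene)acetaldehyde (toluene, 80 °C) to (E)-3-[3,4-bis(benzyloxy)phenyl]prop-2-enal F1. Phenol 8 and F1 are then joined by an iminium-catalysed asymmetric Friedel–Crafts alkylation and hemiacetalisation (diarylprolinol trimethylsilyl ether, benzoic acid co-catalyst, CH2Cl2, 0 °C to rt). Ring A should react at the carbon para to its benzyloxy group, the phenol oxygen should close onto the aldehyde, and lactol 14 should result, with the catalyst antipode chosen for (4R). This forms C4–C4a and O1–C2 instead of the two C–C bonds of step 8. Steps 9 and 10 follow unchanged.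

2. Step 7. The exchange equilibrium may not be driven to completion, the orthoformate may revert to the phenol on handling or disproportionate to diaryl orthoformates, or the electron-rich ring A may be C-formylated. Fallback, setting out from 8 and returning at 11, is a base-mediated, irreversible build-up instead of an acid equilibrium. Phenol 8 is deprotonated with NaH (THF, 0 °C) to sodium 3-(benzyloxy)-4-[2-(3,4-dimethoxyphenyl)ethyl]phenolate F2. This is added to excess dichloromethyl methyl ether at −78 °C to give 2-(benzyloxy)-4-[chloro(methoxy)methoxy]-1-[2-(3,4-dimethoxyphenyl)ethyl]benzene F3. After removal of the excess reagent, NaOMe in MeOH replaces the remaining chloride to give orthoformate 11.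

3. Step 4. The aryl benzyl ether may be partly hydrogenolysed alongside alkene saturation, or the reduction may stall on the poisoned catalyst. Fallback, setting out from 6 and returning at 7, gives up the chemoselectivity. Exhaustive hydrogenation over unpoisoned Pd/C (H2, EtOAc/MeOH) should saturate the alkene and remove the benzyl group to give 2-[2-(3,4-dimethoxyphenyl)ethyl]-5-(methoxymethoxy)phenol F4. Re-benzylation (BnBr, K2CO3, DMF, 60 °C) then returns 7.

**Further compounds**
F1 | step 8 | (E)-3-[3,4-bis(benzyloxy)phenyl]prop-2-enal | O=C/C=C/c1ccc(OCc2ccccc2)c(OCc2ccccc2)c1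
F2 | step 7 | sodium 3-(benzyloxy)-4-[2-(3,4-dimethoxyphenyl)ethyl]phenolate | COc1ccc(CCc2ccc([O-])cc2OCc2ccccc2)cc1OC.[Na+]
F3 | step 7 | 2-(benzyloxy)-4-[chloro(methoxy)methoxy]-1-[2-(3,4-dimethoxyphenyl)ethyl]benzene | COc1ccc(CCc2ccc(OC(Cl)OC)cc2OCc2ccccc2)cc1OC
F4 | step 4 | 2-[2-(3,4-dimethoxyphenyl)ethyl]-5-(methoxymethoxy)phenol | COCOc1ccc(CCc2ccc(OC)c(OC)c2)c(O)c1
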